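The ratio I follow is what J does to D against what J does to Q.

    D + X → J + L (k1 = 0.19 M⁻¹ s⁻¹, Ea1 = 49.0 kJ mol⁻¹)
    D + J → L + J, rate k2*[J]*[D] (k2 = 3.1 M⁻¹ s⁻¹, Ea2 = 50.0 kJ mol⁻¹)
    J + Q → J.Q (k3 = 1.9 M⁻¹ s⁻¹, Ea3 = 42.0 kJ mol⁻¹)
    J + L → J.L (k4 = 0.030 M⁻¹ s⁻¹, Ea4 = 54.0 kJ mol⁻¹)
    (constants at 5 °C)
- green: D 3.0 M; Q 0.0300 M; X 30 mM; temperature 5 °C; time 10 s
- red: D 3.0 M; Q 0.0300 M; X 30 mM; temperature 25 °C; time 10 s
* which of these there is most of at the end, counted by the D in it, green (D / L)
* which of these there is most of at the end, counted by the D in it, red (D / L)
* the largest of these amounts at the end, in percent of the D charged, green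
* the largest of these amounts at the end, in percent of the D charged, red
- constants are those at 5 °C; use the activation energies for any other temperature

J is the same J in the second and third steps, so it cancels when I divide one logarithmic fall by the other. X can take 1.00% of D, and I drop that. The selectivity factor S, the second constant over the third, 1.63 at 5 °C, is then the number of decades D falls for each decade Q falls:

ln[c(D) end / c(D) start] = S · ln[c(Q) end / c(Q) start]

In red the activation energies raise S to 2.06. D and L stand level when D has fallen 0.301 of a decade. So Q must fall to 65.4% in green and to 71.4% in red.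

For Q's fall I let J appear after a lag, the inverse of the first constant times c(D), and then decay on Q as charged. That gives the following.

green: lag 1.75 s, Q ends at 68.7%, D at 54.2%

red: lag 0.424 s, Q ends at 43.1%, D at 17.7%

Now take a neighbour of green with 0.0075 M of Q, a quarter of the charge. S is unchanged, and I reckon D at 48.5%.

The forecast gives D at 56% in green and L at 68% in red, holding that “the faster catalysis outruns the faster J loss”. We part on red, where my L is 82.3%.

The flask gives D at 55.7% in green and L at 69.0% in red. The main reason red D ends lower than green D is the difference in temperature: without it, red D stands at 55.7%, not 30.4%. Part of the reason red D stands at 30.4%, not at my figure, is that J + L takes J away: with that step struck out, red D ends at 11.6%. That theft starves D and Q alike, so S survives it: red Q at 56.4% gives D 30.8%, and green Q at 70.3% gives D 56.3%. In the neighbour, Q at 66.6% gives D 51.5%, and the flask holds 51.0%.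

The constants are made up, and the outcome is calculated.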